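# Proposed synthesis of agecorynin E, (2S)-4'-hydroxy-3',5,6,7-tetramethoxyflavanone

**Numbering used throughout**

1 vinylmagnesium bromide · 2 divinylzinc · 3 vanillin acetate · 4 (R)-allylic alcohol · 5 3,4,5-trimethoxyphenol · 6 2-hydroxy-4,5,6-trimethoxyacetophenone · 7 (S)-aryl allyl ether ketone · 8 (S)-silyl enol ether diene · 9 (S)-4-silyloxy-2H-chromene · 10 flavanone acetate · 11 agecorynin E

## Analysis of the target

Agecorynin E is a flavanone: a benzo-fused dihydropyranone (rings A and C) with a guaiacyl ring B on C2. Ring A is fully differentiated, with O1 on C8a, the C4 carbonyl on C4a, methoxyls on C5, C6 and C7 and a single hydrogen on C8. Ring B carries a free hydroxyl at C4' beside a methoxyl at C3'. The only stereocentre is C2, of (S) configuration; it is benzylic, bears O1 and lies β to the C4 ketone. That position makes it labile: base expels the C8a phenoxide by β-elimination and opens ring C to an achiral 2'-hydroxychalcone, and the free para-hydroxyl of ring B assists ionisation of the C2–O1 bond. Other sensitive groups are the oxidisable phenol and the C5 methoxyl, which Lewis acids cleave readily because it sits peri to the carbonyl. The difficulty is therefore not the skeleton but setting C2 as one enantiomer and carrying it to the end without strong base or hot acid. The strategy rests on C3–C4: if the C4 ketone is written as its silyl enol ether, C3=C4 becomes a ring olefin of six-membered ring C, and C2 is then simply an allylic, benzylic aryl ether carbon whose C2–O1 bond can be made beforehand.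

## Retrosynthetic reasoning

**11 back to 9 (through 10).** No skeletal bond is cut. The C4 ketone is written as its tert-butyldimethylsilyl enol ether and the C4' phenol as its acetate. Both masks fall in one acid-catalysed solvolysis, the enol ether first (giving 10), the aryl ester second. Acid is chosen because base would open ring C at O1–C2 and erase the stereocentre. The gain is a C3=C4 double bond inside ring C.

**9 back to 8.** The C3=C4 bond is cut by a ring-closing metathesis transform. It is the one bond of ring C that can be formed without reacting at C2, at O1 or at a carbon of the pentasubstituted ring A. The precursor 8 is an acyclic aryl ether with a vinyl group on C2 and a 1-silyloxyvinyl group on C4a. The forward reaction has to join a monosubstituted olefin to a hindered 1,1-disubstituted enol ether in a six-membered ring, expelling the two terminal methylene carbons, while leaving the allylic, benzylic ether at C2 alone.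

**8 back to 7.** A functional-group change only: the silyl enol ether comes from the methyl ketone. The acetyl group has a single enolisable position, so no regiochemical question arises. The forward step must be non-basic enough to spare the aryl acetate.

**7 back to 4 and 6.** The O1–C2 bond is cut. This splits the molecule into two halves of similar size, each carrying every substituent of one aromatic ring. The forward reaction is an SN2 etherification of a secondary allylic, benzylic alcohol with inversion, so 4 must be (R) to give (S) in 7. The ring B oxygen is kept as an acetate and not as an ether, so that the aryl group does not stabilise a cation at C2 and the substitution stays on the SN2 path. The same acetate leaves in the last step at no extra cost.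

**4 back to 3 and 2 (2 from 1).** The C2–C3 bond is cut. Enantioselective transfer of a vinyl group to aldehyde 3 sets the stereocentre under catalyst control. An organozinc is used because it adds to the aldehyde without attacking the aryl ester. Reagent 2 carries two vinyl groups and is made from two equivalents of commercial 1.

**6 back to 5.** The C4–C4a bond is cut by an ortho-acetylation transform. The oxygenation pattern of ring A is bought complete in 5. Its two free positions are equivalent, so only one regioisomer can form.

## Alternatives that were turned down

**Alternative 1:** Ring A is built by benzannulation, cutting C4a–C5, C8–C8a and C5–C6. In the forward step, irradiation of 1-diazo-3,4-dimethoxybut-3-en-2-one A2 triggers a Wolff rearrangement to vinylketene A4. A4 adds the chiral siloxyalkyne A3 by [2+2] addition, and four-electron ring opening followed by six-electron ring closure gives phenol A1. In its favour, the step is convergent, places every oxygen of ring A by construction, and keeps the stereocentre remote from the reacting centres as a robust silyl ether. Against it, the ring A pattern is commercially available in phenol 5, so building the benzene ring buys nothing for this target. A1 is also far from the end. Its C5 hydroxyl must be methylated, two different silyl groups removed in order, and ring C closed at C2 with inversion, which is the same benzylic substitution risk as in the chosen route. C4 arrives as a methylene group, and oxidising it to the ketone must compete with the C2–H bond, which is benzylic and α to oxygen and hence more easily oxidised. A2 is a labile, heavily oxygenated diazo ketone, and A3 needs several steps of its own. On regiochemical certainty for ring A, and as a platform for analogues, this alternative is the stronger. The chosen strategy instead offers a bought ring A, C4 at the ketone oxidation level from the start, and roughly half the step count.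

**Alternative 2:** The O1–C8a bond is cut. In the forward step the anti-1,3-diol A6, with bromine at C8a, cyclises through its C2 hydroxyl under a palladium diacetate catalyst with a bulky di-tert-butyl(binaphthyl)phosphine and a carbonate base, giving the 2,4-cis chromanol A5. Its strong point is that no bond to C2 is made or broken, so the configuration of C2 cannot be eroded by ionisation. On that point it is stronger than the chosen route, whose etherification happens at the stereocentre itself. Against it, the aryl bromide is very electron-rich and ortho-substituted, so oxidative addition is slow. The alkoxide on divalent palladium, and equally the free benzylic C4 carbinol, can undergo β-hydride elimination, which reduces the bromide and oxidises the alcohol. A6 requires ring A bromination, an asymmetric aldol-type construction and an anti-selective reduction, and the C4 stereocentre so made is then destroyed by oxidation. After the key step an oxidation and a hydrogenolytic debenzylation remain, the latter endangering the benzylic C2–O1 bond. The chosen strategy offers fewer steps, no redundant stereocentre and a ring B protecting group that leaves without hydrogen.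

**Alternative 3:** The C3–C4 and O1–C2 bonds are cut together. In the forward step salicylaldehyde A8 is converted in situ with an orthoformate into the methoxy-substituted ortho-quinone methide A10. Under a chiral phosphoric acid, A10 adds 4-acetoxy-3-methoxystyrene A9 to give the 2,4-cis 4-methoxyflavan A7. On step economy this is the strongest of all: ring C, two bonds and the stereocentre arise in one operation from partners that are each about one step from commercial materials. The weakness is the stereocontrol. The addition is likely to be stepwise through a benzylic cation at C2. A9 has no hydrogen-bond donor by which the chiral anion can hold it. A10 is strongly stabilised by three methoxyls and is therefore a sluggish hetero-diene. The C4 methoxyl must then be converted into the ketone in two further steps under conditions that can ionise C2. The chosen strategy is longer, but it separates stereocontrol from ring formation: C2 is set and can be checked on a simple alcohol, and the ring-closing step is stereochemically innocent.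

Key step: step 6

Remark: the SMILES fixes C2 as (S). (+)-MIB is assumed to deliver the vinyl group to the Re face of 3, the mirror image of the Si-face delivery known for its antipode with dialkylzincs; the sense should be confirmed on 4 and the other ligand antipode used if needed.

## Route

Step 1
Reactants: 1 vinylmagnesium bromide (2 equiv)
Product: 2 divinylzinc
Conditions: ZnCl2 (0.5 equiv relative to 1), THF, 0 °C to rt; 1,4-dioxane, filtration under Ar; vacuum transfer into toluene, stored at −20 °C
Reagents that add atoms: zinc chloride, Cl[Zn]Cl; vinylmagnesium bromide (the second equivalent of 1), C=C[Mg]Br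
Why: Transmetalation of two equivalents of the Grignard reagent with one equivalent of ZnCl2 gives the diorganozinc, each of its two vinyl groups coming from one molecule of 1; the magnesium halide is removed because it would promote an uncatalysed, racemic addition in step 2.

Step 2
Reactants: 3 vanillin acetate (4-formyl-2-methoxyphenyl acetate); 2 divinylzinc
Product: 4 4-[(1R)-1-hydroxyprop-2-en-1-yl]-2-methoxyphenyl acetate
Conditions: 2 (1.5 equiv), (+)-MIB [(2R)-3-exo-morpholinoisoborneol] (5 mol %), toluene, −30 to 0 °C; aq. NH4Cl
Reagents that add atoms: none
Why: Amino-alcohol-catalysed enantioselective addition of a diorganozinc to an aryl aldehyde: the zinc aminoalkoxide binds the aldehyde and a second molecule of 2 in a bimetallic transition state and should deliver the vinyl group to the Re face, giving (R); the organozinc is not nucleophilic enough to attack the aryl acetate.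

Step 3
Reactants: 5 3,4,5-trimethoxyphenol
Product: 6 1-(2-hydroxy-4,5,6-trimethoxyphenyl)ethan-1-one
Conditions: AcOH, BF3·OEt2 (3 equiv), 85 °C; then H2O
Reagents that add atoms: acetic acid, CC(=O)O
Why: BF3-mediated ortho C-acetylation of a phenol (Friedel–Crafts acylation, in part through the O-acetate and a Fries rearrangement); the two free positions of 5 are equivalent, so one regioisomer results, and the product is held as its difluoroboron chelate, which blocks a second acylation and is hydrolysed on work-up.

Step 4
Reactants: 4 4-[(1R)-1-hydroxyprop-2-en-1-yl]-2-methoxyphenyl acetate; 6 1-(2-hydroxy-4,5,6-trimethoxyphenyl)ethan-1-one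
Product: 7 4-[(1S)-1-(2-acetyl-3,4,5-trimethoxyphenoxy)prop-2-en-1-yl]-2-methoxyphenyl acetate
Conditions: PPh3, DIAD, toluene, −20 °C to rt; chromatography on Et3N-washed silica
Reagents that add atoms: none
Why: Mitsunobu etherification: the acidic, acetyl-activated phenol 6 protonates the betaine and its phenoxide displaces the alkoxyphosphonium ion of 4 by SN2 with inversion, (R) to (S); the para-acetoxy and meta-methoxy groups give the benzylic carbon no more cation stabilisation than a plain phenyl would, and the non-polar solvent and low temperature further disfavour SN1 and SN2' paths.

Step 5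
Reactants: 7 4-[(1S)-1-(2-acetyl-3,4,5-trimethoxyphenoxy)prop-2-en-1-yl]-2-methoxyphenyl acetate
Product: 8 4-[(1S)-1-{2-[1-(tert-butyldimethylsilyloxy)ethenyl]-3,4,5-trimethoxyphenoxy}prop-2-en-1-yl]-2-methoxyphenyl acetate
Conditions: TBSOTf (1.3 equiv), Et3N (3 equiv), CH2Cl2, 0 °C
Reagents that add atoms: tert-butyldimethylsilyl trifluoromethanesulfonate, CC(C)(C)[Si](C)(C)OS(=O)(=O)C(F)(F)F
Why: Soft enolisation of a methyl ketone with a silyl triflate and a tertiary amine gives the only possible silyl enol ether; the conditions are too weakly basic to touch the aryl acetate or the non-acidic C2–H, and the excess amine keeps the medium from ionising the allylic ether.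

Step 6
Reactants: 8 4-[(1S)-1-{2-[1-(tert-butyldimethylsilyloxy)ethenyl]-3,4,5-trimethoxyphenoxy}prop-2-en-1-yl]-2-methoxyphenyl acetate
Product: 9 4-[(2S)-4-(tert-butyldimethylsilyloxy)-5,6,7-trimethoxy-2H-chromen-2-yl]-2-methoxyphenyl acetate
Conditions: second-generation Grubbs catalyst RuCl2(=CHPh)(H2IMes)(PCy3) (5–10 mol %), 1,4-benzoquinone (10 mol %), degassed toluene (0.005 M), 40–60 °C, Ar sparge, dark
Reagents that add atoms: none
Why: Ring-closing olefin metathesis by the Chauvin mechanism: the ruthenium benzylidene exchanges first with the unhindered vinyl group on C2, placing the carbene on C3. This carbene adds intramolecularly to the 1,1-disubstituted silyl enol ether with ruthenium on its methylene carbon, and cycloreversion of the ruthenacyclobutane forms C3=C4 and releases Ru=CH2, which carries the chain, with ethylene as the only co-product. The closest known reaction types are the ring-closing metathesis of olefinic silyl enol ethers to cyclic silyl enol ethers, including aryl-tethered cases that give 4-silyloxy-1,2-dihydroquinolines, and of 2-vinylaryl allyl ethers to 2H-chromenes. Ring C closes as a six-membered ring from a 1,7-diene whose two olefins are held ortho to each other on ring A, so cyclisation is entropically favoured and strain-free. No stereocentre is formed, and C2, set in steps 2 and 4, is untouched because neither its C–H nor its C–O bond takes part under the neutral catalyst. The step needs initiation at the vinyl group, ring closure in preference to intermolecular metathesis, and no olefin migration: the enol ether is too hindered and electron-rich to initiate or dimerise, high dilution with removal of ethylene favours the ring, and benzoquinone traps ruthenium hydrides. The peri contact between the C4 silyloxy group and the C5 methoxyl will slow closure relative to unsubstituted models, so the second-generation Hoveyda–Grubbs catalyst RuCl2(H2IMes)(=CH-C6H4-2-OiPr) at 60 °C is the first variation, and heat and light are kept low to prevent electrocyclic ring opening of the 2H-chromene, which would scramble C2.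

Step 7
Reactants: 9 4-[(2S)-4-(tert-butyldimethylsilyloxy)-5,6,7-trimethoxy-2H-chromen-2-yl]-2-methoxyphenyl acetate
Product: 11 agecorynin E [(2S)-2-(4-hydroxy-3-methoxyphenyl)-5,6,7-trimethoxychroman-4-one], via flavanone acetate 10 (not isolated)
Conditions: HCl (0.5 M) in MeOH, 0 °C to rt
Reagents that add atoms: none
Why: Acid-catalysed solvolysis: protonation of the silyl enol ether at C3 and transfer of silicon to methanol should give ketone 10 quickly, and the same medium then transesterifies the aryl acetate to free the phenol; acid is used because base would open ring C by β-elimination and racemise C2.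

## Compound list

1 | vinylmagnesium bromide | C=C[Mg]Br | starting material
2 | divinylzinc | C=C[Zn]C=C | intermediate
3 | vanillin acetate (4-formyl-2-methoxyphenyl acetate) | CC(=O)Oc1ccc(C=O)cc1OC | starting material
4 | 4-[(1R)-1-hydroxyprop-2-en-1-yl]-2-methoxyphenyl acetate | C=C[C@@H](O)c1ccc(OC(C)=O)c(OC)c1 | intermediate
5 | 3,4,5-trimethoxyphenol | COc1cc(O)cc(OC)c1OC | starting material
6 | 1-(2-hydroxy-4,5,6-trimethoxyphenyl)ethan-1-one | CC(=O)c1c(O)cc(OC)c(OC)c1OC | intermediate
7 | 4-[(1S)-1-(2-acetyl-3,4,5-trimethoxyphenoxy)prop-2-en-1-yl]-2-methoxyphenyl acetate | C=C[C@H](Oc1cc(OC)c(OC)c(OC)c1C(C)=O)c1ccc(OC(C)=O)c(OC)c1 | intermediate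
8 | 4-[(1S)-1-{2-[1-(tert-butyldimethylsilyloxy)ethenyl]-3,4,5-trimethoxyphenoxy}prop-2-en-1-yl]-2-methoxyphenyl acetate | C=C[C@H](Oc1cc(OC)c(OC)c(OC)c1C(=C)O[Si](C)(C)C(C)(C)C)c1ccc(OC(C)=O)c(OC)c1 | intermediate
9 | 4-[(2S)-4-(tert-butyldimethylsilyloxy)-5,6,7-trimethoxy-2H-chromen-2-yl]-2-methoxyphenyl acetate | COc1cc([C@@H]2C=C(O[Si](C)(C)C(C)(C)C)c3c(cc(OC)c(OC)c3OC)O2)ccc1OC(C)=O | intermediate
10 | 4-[(2S)-5,6,7-trimethoxy-4-oxochroman-2-yl]-2-methoxyphenyl acetate (flavanone acetate, not isolated) | COc1cc([C@@H]2CC(=O)c3c(cc(OC)c(OC)c3OC)O2)ccc1OC(C)=O | intermediate
11 | agecorynin E, (2S)-2-(4-hydroxy-3-methoxyphenyl)-5,6,7-trimethoxychroman-4-one | COc1cc([C@@H]2CC(=O)c3c(cc(OC)c(OC)c3OC)O2)ccc1O | target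

## Step count and least certain steps

Total: 7 steps. Longest linear sequence: 6 steps (steps 1, 2, 4, 5, 6, 7, starting from 1); the branch to 6 is one step (step 3).

**Step 6 (key step).** The most likely failure is slow or absent ring closure. The enol ether is 1,1-disubstituted and electron-rich, it is flanked by the C5 methoxyl, and the product carries a peri interaction between the C4 silyloxy and C5 methoxy groups. A stalled catalyst then decomposes to ruthenium hydrides, which can migrate the allyl ether double bond, or the vinyl groups dimerise by cross-metathesis. Forcing temperatures could erode C2 through reversible electrocyclic opening of the 2H-chromene.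

Fallback: the C4 oxygen is introduced after ring closure instead of being carried through it. The fallback sets out from 7 and returns at 10. Reduction of the ketone with Zn(BH4)2 in Et2O at 0 °C, where a ketone is reduced much faster than an aryl ester or an olefin, should give 4-[(1S)-1-{2-(1-hydroxyethyl)-3,4,5-trimethoxyphenoxy}prop-2-en-1-yl]-2-methoxyphenyl acetate F1. Dehydration with the Burgess reagent (benzene, 50 °C) should give the styrene 4-[(1S)-1-(2-ethenyl-3,4,5-trimethoxyphenoxy)prop-2-en-1-yl]-2-methoxyphenyl acetate F2. Ring-closing metathesis of its two monosubstituted olefins (second-generation Grubbs catalyst, CH2Cl2, 40 °C), a closure of well-established type, should give 4-[(2S)-5,6,7-trimethoxy-2H-chromen-2-yl]-2-methoxyphenyl acetate F3. Mukaiyama hydration (Co(acac)2, PhSiH3, O2, THF/i-PrOH, rt) should place hydrogen on C3 and oxygen on the benzylic C4, giving 4-[(2S)-4-hydroxy-5,6,7-trimethoxychroman-2-yl]-2-methoxyphenyl acetate F4. Oxidation with Dess–Martin periodinane (NaHCO3, CH2Cl2) should give 10, which is taken on as in the second half of step 7.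

**Step 4.** The most likely failure is loss of configurational purity through ionisation of the alkoxyphosphonium ion (SN1), together with SN2' attack leading to the achiral cinnamyl ether. The carbinol carbon is both allylic and benzylic, and the hydrogen-bonded phenol is a sluggish nucleophile. The product ether is also acid-sensitive on silica.

Fallback: the stereocentre and the C2–O1 bond are made together by enantioselective allylic substitution. The fallback sets out from 4 (of any enantiomeric purity) and 6, and returns at 7. 1,3-Transposition of the hydroxyl (Ph3SiOReO3 cat., Et2O, 0 °C) should give the conjugated 4-[(1E)-3-hydroxyprop-1-en-1-yl]-2-methoxyphenyl acetate F5. Acylation with ClCO2Me and pyridine should give (2E)-3-(4-acetoxy-3-methoxyphenyl)prop-2-en-1-yl methyl carbonate F6. Branch-selective etherification of F6 with 6 should give 7; the catalyst is [Ir(cod)Cl]2 with a binaphthol-derived bis(1-phenylethyl)phosphoramidite, activated with propylamine, in THF at rt. Phenol 6 is used free with a catalytic base, so that the methoxide released from the carbonate is quenched by proton transfer and does not attack the aryl acetate. The ligand antipode that gives the (S)-ether is fixed by a test run.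

**Step 2.** The most likely failure is insufficient enantioselectivity. Residual magnesium halide promotes a background addition, and divinylzinc is harder to handle and less well behaved than dialkylzincs.

Fallback: resolution replaces asymmetric addition. The fallback sets out from 3 and 1 and returns at 4. Direct addition of 1 to 3 (THF, −78 °C, cold quench; the aldehyde is far more electrophilic than the aryl ester) should give racemic 4-(1-hydroxyprop-2-en-1-yl)-2-methoxyphenyl acetate F7. Sharpless kinetic resolution (Ti(OiPr)4, D-(−)-diisopropyl tartrate, t-BuOOH, 4 Å sieves, CH2Cl2, −20 °C, to slightly beyond half conversion) should consume the (S)-enantiomer as the erythro epoxy alcohol 4-{(R)-hydroxy[(2S)-oxiran-2-yl]methyl}-2-methoxyphenyl acetate F8 and leave (R)-4. The cost is at most half of the material and a slow epoxidation of a monosubstituted olefin.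

**Step 7.** The most likely failure is partial racemisation at C2 if acid strength or time has to be raised to complete the acetate cleavage. Possible paths are benzylic ionisation assisted by the freed para-hydroxyl and ring opening to the chalcone. Incomplete deacetylation is the other outcome.

Fallback: the two unmaskings are separated and run near neutrality. The fallback sets out from 9, passes through isolated 10 and returns at 11. Pyridine-buffered HF·pyridine in THF at 0 °C should cleave the silyl enol ether to 10. Lipase-catalysed butanolysis (immobilised Candida antarctica lipase B, n-BuOH, t-BuOMe, 40 °C) should then remove the aryl acetate without acid or base. This fallback makes no compound outside the list.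

## Further compounds

F1 | step 6 | 4-[(1S)-1-{2-(1-hydroxyethyl)-3,4,5-trimethoxyphenoxy}prop-2-en-1-yl]-2-methoxyphenyl acetate (carbinol epimers) | C=C[C@H](Oc1cc(OC)c(OC)c(OC)c1C(C)O)c1ccc(OC(C)=O)c(OC)c1
F2 | step 6 | 4-[(1S)-1-(2-ethenyl-3,4,5-trimethoxyphenoxy)prop-2-en-1-yl]-2-methoxyphenyl acetate | C=C[C@H](Oc1cc(OC)c(OC)c(OC)c1C=C)c1ccc(OC(C)=O)c(OC)c1
F3 | step 6 | 4-[(2S)-5,6,7-trimethoxy-2H-chromen-2-yl]-2-methoxyphenyl acetate | COc1cc([C@@H]2C=Cc3c(cc(OC)c(OC)c3OC)O2)ccc1OC(C)=O
F4 | step 6 | 4-[(2S)-4-hydroxy-5,6,7-trimethoxychroman-2-yl]-2-methoxyphenyl acetate (C4 epimers) | COc1cc([C@@H]2CC(O)c3c(cc(OC)c(OC)c3OC)O2)ccc1OC(C)=O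
F5 | step 4 | 4-[(1E)-3-hydroxyprop-1-en-1-yl]-2-methoxyphenyl acetate | CC(=O)Oc1ccc(/C=C/CO)cc1OC
F6 | step 4 | (2E)-3-(4-acetoxy-3-methoxyphenyl)prop-2-en-1-yl methyl carbonate | COC(=O)OC/C=C/c1ccc(OC(C)=O)c(OC)c1
F7 | step 2 | racemic 4-(1-hydroxyprop-2-en-1-yl)-2-methoxyphenyl acetate | C=CC(O)c1ccc(OC(C)=O)c(OC)c1
F8 | step 2 | 4-{(R)-hydroxy[(2S)-oxiran-2-yl]methyl}-2-methoxyphenyl acetate | O[C@@H]([C@@H]1CO1)c1ccc(OC(C)=O)c(OC)c1
F0 | step 7 | none | none
A1 | alternative 1 | (R)-2-[3-(4-benzyloxy-3-methoxyphenyl)-3-(tert-butyldimethylsilyloxy)propyl]-5,6-dimethoxy-3-(triisopropylsilyloxy)phenol | COc1cc(O[Si](C(C)C)(C(C)C)C(C)C)c(CC[C@@H](O[Si](C)(C)C(C)(C)C)c2ccc(OCc3ccccc3)c(OC)c2)c(O)c1OC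
A2 | alternative 1 | 1-diazo-3,4-dimethoxybut-3-en-2-one | COC=C(OC)C(=O)C=[N+]=[N-]
A3 | alternative 1 | (R)-1-benzyloxy-4-[1-(tert-butyldimethylsilyloxy)-5-(triisopropylsilyloxy)pent-4-yn-1-yl]-2-methoxybenzene | CC(C)[Si](OC#CCC[C@@H](O[Si](C)(C)C(C)(C)C)c1ccc(OCc2ccccc2)c(OC)c1)(C(C)C)C(C)C
A4 | alternative 1 | 3,4-dimethoxybuta-1,3-dien-1-one (vinylketene) | COC=C(OC)C=C=O
A5 | alternative 2 | (2S,4S)-2-(4-benzyloxy-3-methoxyphenyl)-5,6,7-trimethoxychroman-4-ol | COc1cc([C@@H]2C[C@H](O)c3c(cc(OC)c(OC)c3OC)O2)ccc1OCc1ccccc1
A6 | alternative 2 | (1S,3S)-3-(4-benzyloxy-3-methoxyphenyl)-1-(6-bromo-2,3,4-trimethoxyphenyl)propane-1,3-diol | COc1cc([C@@H](O)C[C@H](O)c2c(Br)cc(OC)c(OC)c2OC)ccc1OCc1ccccc1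
A7 | alternative 3 | (2S,4S)-2-(4-acetoxy-3-methoxyphenyl)-4,5,6,7-tetramethoxychroman | COc1cc([C@@H]2C[C@H](OC)c3c(cc(OC)c(OC)c3OC)O2)ccc1OC(C)=O
A8 | alternative 3 | 6-hydroxy-2,3,4-trimethoxybenzaldehyde | O=Cc1c(O)cc(OC)c(OC)c1OC
A9 | alternative 3 | 4-acetoxy-3-methoxystyrene (4-ethenyl-2-methoxyphenyl acetate) | C=Cc1ccc(OC(C)=O)c(OC)c1
A10 | alternative 3 | 3,4,5-trimethoxy-6-(methoxymethylidene)cyclohexa-2,4-dien-1-one (ortho-quinone methide) | COC=C1C(=O)C=C(OC)C(OC)=C1OC
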